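**Retrosynthetic overview**
1. The C14–O ester bond is made last, by Mitsunobu esterification of dauca-4,8-dien-14-ol with unprotected vanillic acid.
2. Ring B (the cycloheptene) is closed second, at C8=C9, by intramolecular Wittig reaction of a C9 ylide with a C8 ketone. C6–C7 comes from alkylation of a silyloxyacetone enolate by a C6 allylic bromide, and the C4 isopropyl group from iron-catalysed coupling of a C4 enol triflate.
3. Ring A (the five-membered ring) is closed first, at C1–C5, by insertion of a rhodium carbenoid at C5 into the tertiary C1–H bond of an acyclic α-diazo-β-keto ester.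
4. Feature behind the plan: the quaternary fusion carbon C1, shared by ring A and ring B and carrying the C15 methyl group, is the methyl-bearing stereocentre of (S)-citronellol with its hydrogen replaced by the bond to C5. C5 stands 1,5 to it across C4, which is a ketone carbon until the isopropyl group is attached.
5. The diazo keto ester comes from (S)-citronellol in four steps: silylation, ozonolysis, Roskamp homologation, diazo transfer.

Key step: step 5

Remark: atoms carry daucane numbers (C1 quaternary with methyl C15; C2, C3 ring A CH2; C4 isopropyl-bearing; C5 fusion carbon; C6, C7, C10 ring B CH2; C8 bearing C14; C9 vinyl CH), and because the ester alkyl group is lost in step 8, the ethyl ester delivered by commercial ethyl diazoacetate is carried through steps 3 to 7.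

**Route**

Step 1
Reactants: 1 (S)-citronellol
Product: 2 tert-butyl{[(3S)-3,7-dimethyloct-6-en-1-yl]oxy}dimethylsilane
Conditions: TBSCl, imidazole, DMF, 0 °C → rt
Reagents that add atoms: tert-butyldimethylsilyl chloride, CC(C)(C)[Si](C)(C)Cl
Why: Silyl ether formation at the primary hydroxyl group protects the future C9 oxygen through the oxidative, organometallic and hydride steps and leaves the stereocentre untouched.

Step 2
Reactants: 2 tert-butyl{[(3S)-3,7-dimethyloct-6-en-1-yl]oxy}dimethylsilane
Product: 4 (4S)-6-[(tert-butyldimethylsilyl)oxy]-4-methylhexanal, via secondary ozonide 3 (not isolated)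
Conditions: O3, CH2Cl2, −78 °C; then PPh3, −78 °C → rt
Reagents that add atoms: ozone, [O-][O+]=O
Why: Reductive ozonolysis (Criegee mechanism) cleaves the only alkene, an electron-rich trisubstituted one, to the aldehyde and acetone, with no epimerisable centre next to the new carbonyl group and the silyl ether inert.

Step 3
Reactants: 4 (4S)-6-[(tert-butyldimethylsilyl)oxy]-4-methylhexanal; 5 ethyl diazoacetate
Product: 6 ethyl (6S)-8-[(tert-butyldimethylsilyl)oxy]-6-methyl-3-oxooctanoate
Conditions: SnCl2 (10 mol %), CH2Cl2, rt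
Reagents that add atoms: none
Why: Roskamp homologation, in which the diazo carbon adds to the SnCl2-activated aldehyde and a 1,2-hydride shift with loss of N2 gives the β-keto ester directly under conditions mild enough for the silyl ether.

Step 4
Reactants: 6 ethyl (6S)-8-[(tert-butyldimethylsilyl)oxy]-6-methyl-3-oxooctanoate
Product: 7 ethyl (6S)-8-[(tert-butyldimethylsilyl)oxy]-2-diazo-6-methyl-3-oxooctanoate
Conditions: p-ABSA, Et3N, MeCN, 0 °C → rt
Reagents that add atoms: 4-acetamidobenzenesulfonyl azide (p-ABSA), CC(=O)Nc1ccc(cc1)S(=O)(=O)N=[N+]=[N-]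
Why: Regitz diazo transfer, in which the enolate of the active methylene group attacks the sulfonyl azide and the triazene intermediate collapses to the α-diazo-β-keto ester and the sulfonamide.

Step 5
Reactants: 7 ethyl (6S)-8-[(tert-butyldimethylsilyl)oxy]-2-diazo-6-methyl-3-oxooctanoate
Product: 8 ethyl (2R)-2-{2-[(tert-butyldimethylsilyl)oxy]ethyl}-2-methyl-5-oxocyclopentane-1-carboxylate (ring carbon 1 = C5, epimers in equilibrium through the enol)
Conditions: Rh2(OAc)4 (1 mol %), CH2Cl2, rt, slow addition of 7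
Reagents that add atoms: none
Why: Rh2(OAc)4 expels N2 from the diazo group to give an electrophilic dirhodium carbenoid at C5, which inserts into the C1–H bond in a concerted three-centre process in which hydrogen transfer and C1–C5 bond formation occur together. The closest known reaction type is the dirhodium tetracarboxylate-catalysed intramolecular 1,5 C–H insertion of α-diazo-β-keto esters to 2-alkoxycarbonylcyclopentanones. The cyclopentanone ring closes by 1,5 insertion, the carbenoid carbon reaching C1–H across C4, C3 and C2 through a six-membered transition state that includes the migrating hydrogen. The C1 stereocentre is controlled by the substrate: the new bond forms on the face that the hydrogen occupied, so the configuration of (S)-citronellol is retained as C1 becomes quaternary (the descriptor changes from S to R only because the priorities change), while C5 is epimerisable and becomes sp2 in step 6. The step needs site selectivity for the tertiary C1–H bond over the C3 and C2 methylene groups (three- and four-membered rings), the C10 methylene and C15 methyl groups (six-membered ring) and the ether-activated C9–H bonds (seven-membered ring), and this is secured by the strong preference for five-membered ring formation, reinforced by the electron-rich tertiary C–H bond.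

Step 6
Reactants: 8 ethyl (2R)-2-{2-[(tert-butyldimethylsilyl)oxy]ethyl}-2-methyl-5-oxocyclopentane-1-carboxylate
Product: 10 ethyl (5R)-5-{2-[(tert-butyldimethylsilyl)oxy]ethyl}-5-methyl-2-[(trifluoromethanesulfonyl)oxy]cyclopent-1-ene-1-carboxylate, via sodium enolate 9 (not isolated)
Conditions: NaH, CH2Cl2, 0 °C; then Tf2O, 0 °C
Reagents that add atoms: trifluoromethanesulfonic anhydride, O=S(=O)(OS(=O)(=O)C(F)(F)F)C(F)(F)F
Why: Enol triflate formation by O-sulfonylation of the β-keto ester enolate, which can form only at C5 between the two carbonyl groups, so the C4=C5 enol triflate should arise as a single regioisomer.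

Step 7
Reactants: 10 ethyl (5R)-5-{2-[(tert-butyldimethylsilyl)oxy]ethyl}-5-methyl-2-[(trifluoromethanesulfonyl)oxy]cyclopent-1-ene-1-carboxylate
Product: 11 ethyl (5R)-5-{2-[(tert-butyldimethylsilyl)oxy]ethyl}-5-methyl-2-(propan-2-yl)cyclopent-1-ene-1-carboxylate
Conditions: iPrMgCl, Fe(acac)3 (5 mol %), THF/NMP, −30 °C
Reagents that add atoms: isopropylmagnesium chloride, CC(C)[Mg]Cl
Why: Iron-catalysed Kumada-type cross-coupling of an ester-activated alkenyl triflate with an alkyl Grignard reagent is faster at −30 °C than attack of the Grignard reagent on the ester and places the isopropyl group on C4 with the alkene position fixed.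

Step 8
Reactants: 11 ethyl (5R)-5-{2-[(tert-butyldimethylsilyl)oxy]ethyl}-5-methyl-2-(propan-2-yl)cyclopent-1-ene-1-carboxylate
Product: 12 [(5R)-5-{2-[(tert-butyldimethylsilyl)oxy]ethyl}-5-methyl-2-(propan-2-yl)cyclopent-1-en-1-yl]methanol
Conditions: iBu2AlH, CH2Cl2, −78 → 0 °C; aq. KNaC4H4O6 work-up
Reagents that add atoms: none
Why: Hydride reduction of the α,β-unsaturated ester by iBu2AlH proceeds by 1,2-addition through the aldehyde to the allylic alcohol and touches neither the silyl ether nor the tetrasubstituted alkene.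

Step 9
Reactants: 12 [(5R)-5-{2-[(tert-butyldimethylsilyl)oxy]ethyl}-5-methyl-2-(propan-2-yl)cyclopent-1-en-1-yl]methanol
Product: 13 {2-[(1R)-2-(bromomethyl)-1-methyl-3-(propan-2-yl)cyclopent-2-en-1-yl]ethoxy}(tert-butyl)dimethylsilane
Conditions: CBr4, PPh3, CH2Cl2, 0 °C
Reagents that add atoms: carbon tetrabromide, BrC(Br)(Br)Br
Why: Appel reaction, in which bromide displaces the alkoxyphosphonium ion at the primary allylic C6 under neutral conditions that spare the silyl ether, allylic transposition to the fully substituted C4 being disfavoured.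

Step 10
Reactants: 14 hydroxyacetone
Product: 15 1-[(tert-butyldiphenylsilyl)oxy]propan-2-one
Conditions: TBDPSCl, imidazole, CH2Cl2, 0 °C → rt
Reagents that add atoms: tert-butyldiphenylsilyl chloride, CC(C)(C)[Si](Cl)(c1ccccc1)c1ccccc1
Why: Silyl ether formation at the primary hydroxyl group installs a bulky, acid-stable protecting group on the future C14 oxygen that is orthogonal to the tert-butyldimethylsilyl ether at C9.

Step 11
Reactants: 15 1-[(tert-butyldiphenylsilyl)oxy]propan-2-one; 13 {2-[(1R)-2-(bromomethyl)-1-methyl-3-(propan-2-yl)cyclopent-2-en-1-yl]ethoxy}(tert-butyl)dimethylsilane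
Product: 17 4-[(5R)-5-{2-[(tert-butyldimethylsilyl)oxy]ethyl}-5-methyl-2-(propan-2-yl)cyclopent-1-en-1-yl]-1-[(tert-butyldiphenylsilyl)oxy]butan-2-one, via lithium enolate 16 (not isolated)
Conditions: 15 (3 equiv), LiN(iPr)2, THF, −78 °C; then 13, DMPU, −78 → −20 °C
Reagents that add atoms: none
Why: Kinetic enolate alkylation, in which LiN(iPr)2 at −78 °C should remove a proton from the unhindered methyl group in preference to the CH2 group shielded by the bulky silyloxy substituent, and the excess enolate displaces the primary allylic bromide by SN2 to form C6–C7.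

Step 12
Reactants: 17 4-[(5R)-5-{2-[(tert-butyldimethylsilyl)oxy]ethyl}-5-methyl-2-(propan-2-yl)cyclopent-1-en-1-yl]-1-[(tert-butyldiphenylsilyl)oxy]butan-2-one
Product: 18 1-[(tert-butyldiphenylsilyl)oxy]-4-[(5R)-5-(2-hydroxyethyl)-5-methyl-2-(propan-2-yl)cyclopent-1-en-1-yl]butan-2-one
Conditions: PPTS (cat.), MeOH/CH2Cl2, rt
Reagents that add atoms: none
Why: Acid-catalysed methanolysis of a silyl ether cleaves the primary tert-butyldimethylsilyl ether far faster than the tert-butyldiphenylsilyl ether, so only the C9 hydroxyl group should be freed.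

Step 13
Reactants: 18 1-[(tert-butyldiphenylsilyl)oxy]-4-[(5R)-5-(2-hydroxyethyl)-5-methyl-2-(propan-2-yl)cyclopent-1-en-1-yl]butan-2-one
Product: 19 1-[(tert-butyldiphenylsilyl)oxy]-4-[(5R)-5-(2-iodoethyl)-5-methyl-2-(propan-2-yl)cyclopent-1-en-1-yl]butan-2-one
Conditions: I2, PPh3, imidazole, CH2Cl2, 0 °C → rt
Reagents that add atoms: iodine, II
Why: Appel-type iodination (Garegg–Samuelsson conditions), in which iodide displaces the alkoxyphosphonium ion at the unhindered primary C9 while the ketone and the remaining silyl ether are inert.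

Step 14
Reactants: 19 1-[(tert-butyldiphenylsilyl)oxy]-4-[(5R)-5-(2-iodoethyl)-5-methyl-2-(propan-2-yl)cyclopent-1-en-1-yl]butan-2-one
Product: 20 {2-[(1R)-2-{4-[(tert-butyldiphenylsilyl)oxy]-3-oxobutyl}-1-methyl-3-(propan-2-yl)cyclopent-2-en-1-yl]ethyl}triphenylphosphonium iodide
Conditions: PPh3, MeCN, 80 °C
Reagents that add atoms: triphenylphosphine, c1ccc(cc1)P(c1ccccc1)c1ccccc1
Why: Quaternisation of PPh3 by the primary iodide (SN2) gives the phosphonium salt under neutral conditions that leave the ketone untouched.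

Step 15
Reactants: 20 {2-[(1R)-2-{4-[(tert-butyldiphenylsilyl)oxy]-3-oxobutyl}-1-methyl-3-(propan-2-yl)cyclopent-2-en-1-yl]ethyl}triphenylphosphonium iodide
Product: 22 tert-butyl{[(8aR)-8a-methyl-3-(propan-2-yl)-1,2,4,5,8,8a-hexahydroazulen-6-yl]methoxy}diphenylsilane, via phosphorus ylide 21 (not isolated)
Conditions: KN(SiMe3)2, THF (0.005 M), −78 °C → reflux
Reagents that add atoms: none
Why: Intramolecular Wittig olefination, in which the non-stabilised C9 ylide adds to the C8 ketone, the two ends being held close by the C4=C5 alkene and the quaternary C1, and the oxaphosphetane collapses to the ring B C8=C9 alkene whose geometry is fixed by the seven-membered ring, while high dilution suppresses intermolecular olefination.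

Step 16
Reactants: 22 tert-butyl{[(8aR)-8a-methyl-3-(propan-2-yl)-1,2,4,5,8,8a-hexahydroazulen-6-yl]methoxy}diphenylsilane
Product: 23 [(8aR)-8a-methyl-3-(propan-2-yl)-1,2,4,5,8,8a-hexahydroazulen-6-yl]methanol (dauca-4,8-dien-14-ol)
Conditions: Bu4NF, THF, 0 °C → rt
Reagents that add atoms: none
Why: Fluoride-mediated desilylation, driven by the Si–F bond, frees the primary allylic C14 alcohol without acid, so both alkenes should keep their positions.

Step 17
Reactants: 23 [(8aR)-8a-methyl-3-(propan-2-yl)-1,2,4,5,8,8a-hexahydroazulen-6-yl]methanol; 24 vanillic acid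
Product: 25 [(8aR)-8a-methyl-3-(propan-2-yl)-1,2,4,5,8,8a-hexahydroazulen-6-yl]methyl 4-hydroxy-3-methoxybenzoate (target)
Conditions: PPh3, DIAD, THF, 0 °C → rt
Reagents that add atoms: none
Why: Mitsunobu esterification, in which the carboxylic acid, far more acidic than the phenol, protonates the betaine and its carboxylate displaces the primary alkoxyphosphonium ion at C14, so the ester should form without protection of the phenol.

**Compound list**

1 | (S)-citronellol, (3S)-3,7-dimethyloct-6-en-1-ol | CC(C)=CCC[C@H](C)CCO | starting material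
2 | tert-butyl{[(3S)-3,7-dimethyloct-6-en-1-yl]oxy}dimethylsilane | CC(C)=CCC[C@H](C)CCO[Si](C)(C)C(C)(C)C | intermediate
3 | secondary ozonide, tert-butyl{[(3S)-5-(5,5-dimethyl-1,2,4-trioxolan-3-yl)-3-methylpentyl]oxy}dimethylsilane (both configurations at the ozonide carbon) | CC1(C)OOC(CC[C@H](C)CCO[Si](C)(C)C(C)(C)C)O1 | intermediate
4 | (4S)-6-[(tert-butyldimethylsilyl)oxy]-4-methylhexanal | O=CCC[C@H](C)CCO[Si](C)(C)C(C)(C)C | intermediate
5 | ethyl diazoacetate | CCOC(=O)C=[N+]=[N-] | starting material
6 | ethyl (6S)-8-[(tert-butyldimethylsilyl)oxy]-6-methyl-3-oxooctanoate | CCOC(=O)CC(=O)CC[C@H](C)CCO[Si](C)(C)C(C)(C)C | intermediate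
7 | ethyl (6S)-8-[(tert-butyldimethylsilyl)oxy]-2-diazo-6-methyl-3-oxooctanoate | CCOC(=O)C(=[N+]=[N-])C(=O)CC[C@H](C)CCO[Si](C)(C)C(C)(C)C | intermediate
8 | ethyl (2R)-2-{2-[(tert-butyldimethylsilyl)oxy]ethyl}-2-methyl-5-oxocyclopentane-1-carboxylate (ring carbon 1 epimeric) | CCOC(=O)C1C(=O)CC[C@]1(C)CCO[Si](C)(C)C(C)(C)C | intermediate
9 | sodium enolate of 8, sodium (3R)-3-{2-[(tert-butyldimethylsilyl)oxy]ethyl}-2-(ethoxycarbonyl)-3-methylcyclopent-1-en-1-olate | [Na+].CCOC(=O)C1=C([O-])CC[C@]1(C)CCO[Si](C)(C)C(C)(C)C | intermediate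
10 | ethyl (5R)-5-{2-[(tert-butyldimethylsilyl)oxy]ethyl}-5-methyl-2-[(trifluoromethanesulfonyl)oxy]cyclopent-1-ene-1-carboxylate | CCOC(=O)C1=C(OS(=O)(=O)C(F)(F)F)CC[C@]1(C)CCO[Si](C)(C)C(C)(C)C | intermediate
11 | ethyl (5R)-5-{2-[(tert-butyldimethylsilyl)oxy]ethyl}-5-methyl-2-(propan-2-yl)cyclopent-1-ene-1-carboxylate | CCOC(=O)C1=C(C(C)C)CC[C@]1(C)CCO[Si](C)(C)C(C)(C)C | intermediate
12 | [(5R)-5-{2-[(tert-butyldimethylsilyl)oxy]ethyl}-5-methyl-2-(propan-2-yl)cyclopent-1-en-1-yl]methanol | OCC1=C(C(C)C)CC[C@]1(C)CCO[Si](C)(C)C(C)(C)C | intermediate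
13 | {2-[(1R)-2-(bromomethyl)-1-methyl-3-(propan-2-yl)cyclopent-2-en-1-yl]ethoxy}(tert-butyl)dimethylsilane | BrCC1=C(C(C)C)CC[C@]1(C)CCO[Si](C)(C)C(C)(C)C | intermediate
14 | hydroxyacetone, 1-hydroxypropan-2-one | CC(=O)CO | starting material
15 | 1-[(tert-butyldiphenylsilyl)oxy]propan-2-one | CC(=O)CO[Si](c1ccccc1)(c1ccccc1)C(C)(C)C | intermediate
16 | lithium enolate of 15, lithium 3-[(tert-butyldiphenylsilyl)oxy]prop-1-en-2-olate | [Li+].[O-]C(=C)CO[Si](c1ccccc1)(c1ccccc1)C(C)(C)C | intermediate
17 | 4-[(5R)-5-{2-[(tert-butyldimethylsilyl)oxy]ethyl}-5-methyl-2-(propan-2-yl)cyclopent-1-en-1-yl]-1-[(tert-butyldiphenylsilyl)oxy]butan-2-one | O=C(CO[Si](c1ccccc1)(c1ccccc1)C(C)(C)C)CCC2=C(C(C)C)CC[C@]2(C)CCO[Si](C)(C)C(C)(C)C | intermediate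
18 | 1-[(tert-butyldiphenylsilyl)oxy]-4-[(5R)-5-(2-hydroxyethyl)-5-methyl-2-(propan-2-yl)cyclopent-1-en-1-yl]butan-2-one | O=C(CO[Si](c1ccccc1)(c1ccccc1)C(C)(C)C)CCC2=C(C(C)C)CC[C@]2(C)CCO | intermediate
19 | 1-[(tert-butyldiphenylsilyl)oxy]-4-[(5R)-5-(2-iodoethyl)-5-methyl-2-(propan-2-yl)cyclopent-1-en-1-yl]butan-2-one | O=C(CO[Si](c1ccccc1)(c1ccccc1)C(C)(C)C)CCC2=C(C(C)C)CC[C@]2(C)CCI | intermediate
20 | {2-[(1R)-2-{4-[(tert-butyldiphenylsilyl)oxy]-3-oxobutyl}-1-methyl-3-(propan-2-yl)cyclopent-2-en-1-yl]ethyl}triphenylphosphonium iodide | O=C(CO[Si](c1ccccc1)(c1ccccc1)C(C)(C)C)CCC2=C(C(C)C)CC[C@]2(C)CC[P+](c3ccccc3)(c3ccccc3)c3ccccc3.[I-] | intermediate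
21 | phosphorus ylide of 20, 1-[(tert-butyldiphenylsilyl)oxy]-4-{(5R)-5-methyl-2-(propan-2-yl)-5-[2-(triphenyl-λ5-phosphanylidene)ethyl]cyclopent-1-en-1-yl}butan-2-one | O=C(CO[Si](c1ccccc1)(c1ccccc1)C(C)(C)C)CCC2=C(C(C)C)CC[C@]2(C)CC=P(c3ccccc3)(c3ccccc3)c3ccccc3 | intermediate
22 | tert-butyl{[(8aR)-8a-methyl-3-(propan-2-yl)-1,2,4,5,8,8a-hexahydroazulen-6-yl]methoxy}diphenylsilane | CC(C)(C)[Si](OCC1=CC[C@@]2(C)CCC(C(C)C)=C2CC1)(c1ccccc1)c1ccccc1 | intermediate
23 | [(8aR)-8a-methyl-3-(propan-2-yl)-1,2,4,5,8,8a-hexahydroazulen-6-yl]methanol (dauca-4,8-dien-14-ol) | OCC1=CC[C@@]2(C)CCC(C(C)C)=C2CC1 | intermediate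
24 | vanillic acid, 4-hydroxy-3-methoxybenzoic acid | COc1cc(C(=O)O)ccc1O | starting material
25 | [(8aR)-8a-methyl-3-(propan-2-yl)-1,2,4,5,8,8a-hexahydroazulen-6-yl]methyl 4-hydroxy-3-methoxybenzoate | COc1cc(C(=O)OCC2=CC[C@@]3(C)CCC(C(C)C)=C3CC2)ccc1O | target

**Step count**

Total step count: 17.
Longest linear sequence: 16 steps (steps 1 to 9 and 11 to 17, from (S)-citronellol); step 10 is a one-step side branch.

**Steps most likely to fail**

Step 15 (ring B closure by intramolecular Wittig reaction). What may go wrong: the basic ylide removes an α-proton of the ketone instead of adding to it, and intermolecular olefination competes with seven-membered ring closure, so that ring B forms slowly or oligomers form. The fallback sets out from 18 and comes back at 22. The C9 alcohol of 18 is oxidised with Dess–Martin periodinane (NaHCO3, CH2Cl2, rt) to the keto aldehyde F1. Excess Ph3P=CH2 (Ph3PCH3Br, KN(SiMe3)2, THF, 0 °C) converts both carbonyl groups into methylene groups and should give the 1,8-diene F2. Ring-closing metathesis with the second-generation Grubbs catalyst RuCl2(=CHPh)(H2IMes)(PCy3) in CH2Cl2 at 40 °C then joins C8 and C9 with loss of ethylene and gives 22; the tetrasubstituted C4=C5 alkene is too hindered to take part.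

Step 11 (enolate alkylation that forms C6–C7). What may go wrong: deprotonation of ketone 15 on the oxygen-bearing side, or proton transfer between product and enolate that leads to double alkylation. The fallback sets out from 13 and comes back at 23, and carries C14 as a non-enolisable acetal. Commercial 1,1-dimethoxypropan-2-one is deprotonated (LiN(iPr)2, THF, −78 °C) to its lithium enolate F3, which can form only on the methyl side, and is alkylated by 13 to the acetal ketone F4. Bu4NF in THF removes the only silyl group to give the alcohol F5. I2, PPh3 and imidazole give the iodide F6, and PPh3 in MeCN at 80 °C gives the phosphonium iodide F7. KN(SiMe3)2 in THF under high dilution forms the ylide F8, which closes ring B by the same Wittig reaction to the bicyclic dimethyl acetal F9. Aqueous oxalic acid in THF frees the conjugated aldehyde F10, and Luche reduction (NaBH4, CeCl3·7H2O, MeOH, 0 °C) reduces it by 1,2-addition to allylic alcohol 23.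

Step 7 (iron-catalysed coupling with the secondary Grignard reagent). What may go wrong: β-hydride elimination at the isopropyl–iron stage, which reduces the triflate instead of coupling it, or isomerisation of the branched alkyl group to the linear one. The fallback sets out from 10 and comes back at 11. Suzuki–Miyaura coupling of 10 with isopropenylboronic acid pinacol ester (Pd(dppf)Cl2, K3PO4, dioxane/H2O, 60 °C) gives the isopropenyl diene ester F11. Diimide, generated from 2-nitrobenzenesulfonyl hydrazide and Et3N in CH2Cl2 at rt, should then saturate only the 1,1-disubstituted alkene and give 11, the tetrasubstituted, ester-conjugated C4=C5 alkene being inert to diimide.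

**Further compounds**

F1 | step 15 | {(1R)-2-{4-[(tert-butyldiphenylsilyl)oxy]-3-oxobutyl}-1-methyl-3-(propan-2-yl)cyclopent-2-en-1-yl}acetaldehyde | O=C(CO[Si](c1ccccc1)(c1ccccc1)C(C)(C)C)CCC2=C(C(C)C)CC[C@]2(C)CC=O
F2 | step 15 | tert-butyl({2-methylidene-4-[(5R)-5-methyl-2-(propan-2-yl)-5-(prop-2-en-1-yl)cyclopent-1-en-1-yl]butyl}oxy)diphenylsilane | C=C(CO[Si](c1ccccc1)(c1ccccc1)C(C)(C)C)CCC2=C(C(C)C)CC[C@]2(C)CC=C
F3 | step 11 | lithium 3,3-dimethoxyprop-1-en-2-olate | [Li+].[O-]C(=C)C(OC)OC
F4 | step 11 | 4-[(5R)-5-{2-[(tert-butyldimethylsilyl)oxy]ethyl}-5-methyl-2-(propan-2-yl)cyclopent-1-en-1-yl]-1,1-dimethoxybutan-2-one | COC(OC)C(=O)CCC1=C(C(C)C)CC[C@]1(C)CCO[Si](C)(C)C(C)(C)C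
F5 | step 11 | 4-[(5R)-5-(2-hydroxyethyl)-5-methyl-2-(propan-2-yl)cyclopent-1-en-1-yl]-1,1-dimethoxybutan-2-one | COC(OC)C(=O)CCC1=C(C(C)C)CC[C@]1(C)CCO
F6 | step 11 | 4-[(5R)-5-(2-iodoethyl)-5-methyl-2-(propan-2-yl)cyclopent-1-en-1-yl]-1,1-dimethoxybutan-2-one | COC(OC)C(=O)CCC1=C(C(C)C)CC[C@]1(C)CCI
F7 | step 11 | {2-[(1R)-2-(4,4-dimethoxy-3-oxobutyl)-1-methyl-3-(propan-2-yl)cyclopent-2-en-1-yl]ethyl}triphenylphosphonium iodide | COC(OC)C(=O)CCC1=C(C(C)C)CC[C@]1(C)CC[P+](c2ccccc2)(c2ccccc2)c2ccccc2.[I-]
F8 | step 11 | 1,1-dimethoxy-4-{(5R)-5-methyl-2-(propan-2-yl)-5-[2-(triphenyl-λ5-phosphanylidene)ethyl]cyclopent-1-en-1-yl}butan-2-one | COC(OC)C(=O)CCC1=C(C(C)C)CC[C@]1(C)CC=P(c2ccccc2)(c2ccccc2)c2ccccc2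
F9 | step 11 | (8aR)-6-(dimethoxymethyl)-8a-methyl-3-(propan-2-yl)-1,2,4,5,8,8a-hexahydroazulene | COC(OC)C1=CC[C@@]2(C)CCC(C(C)C)=C2CC1
F10 | step 11 | (8aR)-8a-methyl-3-(propan-2-yl)-1,2,4,5,8,8a-hexahydroazulene-6-carbaldehyde | O=CC1=CC[C@@]2(C)CCC(C(C)C)=C2CC1
F11 | step 7 | ethyl (5R)-5-{2-[(tert-butyldimethylsilyl)oxy]ethyl}-5-methyl-2-(prop-1-en-2-yl)cyclopent-1-ene-1-carboxylate | CCOC(=O)C1=C(C(C)=C)CC[C@]1(C)CCO[Si](C)(C)C(C)(C)C
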